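## Retrosynthetic overview

1. Numbering: O1, C2 (bears ring A), C3, C4 (carbinol), C5, C6 (bears the chain C7–C8–ring B). C6 is an ether carbon exactly two carbons away from ring B. C6–C7–C8 can therefore be read as an allyl unit, with C6 as its inner end and C8 as the carbon that is arylated later.
2. Endgame: the target comes from saturation of C7=C8 with loss of three benzyl groups, after desilylation. The C8–ring B bond comes from Heck arylation of a 6-vinyl pyran.
3. Key disconnection O1–C6: palladium-catalysed asymmetric allylic etherification of an open-chain (E)-allylic methyl carbonate that has a free C2 hydroxyl and a silylated C4 oxygen. The pyran is the only ring formed; rings A and B are bought.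
4. Open chain: cross-metathesis installs the carbonate. C2 and C4 (1,3-syn) come from two Brown allylborations of benzylated 5-hydroxyvanillin, with an oxidative alkene cleavage between them. TES on the C2 oxygen and TBS on the C4 oxygen tell the two hydroxyls apart.

Key step: step 9

Abbreviations: ArA = 3,4-bis(benzyloxy)-5-methoxyphenyl (protected ring A). ArB = 4-benzyloxy-3-methoxyphenyl (protected ring B). The pyran locants are also used for the open-chain compounds.

The diphosphine is used as the enantiomer matched to the 6R closure. Both enantiomers are commercial, so the sense of induction is checked in one trial run on 14.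

## Route

Step 1
Reactants: 1 5-hydroxyvanillin
Product: 2 3,4-bis(benzyloxy)-5-methoxybenzaldehyde
Conditions: BnBr (2.4 equiv), K2CO3, DMF, 60 °C, N2
Reagents that add atoms: benzyl bromide, BrCc1ccccc1
Why: Williamson ether synthesis, in which both phenoxides of the catechol are alkylated by the primary benzylic bromide while the aldehyde is inert to carbonate base.

Step 2
Reactants: 2 3,4-bis(benzyloxy)-5-methoxybenzaldehyde; 3 B-allyldiisopinocampheylborane derived from (+)-α-pinene
Product: 5 (S)-1-ArA-but-3-en-1-ol, via borinate ester 4 (not isolated)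
Conditions: 3 (1.3 equiv), Et2O–THF, −78 °C; then 3 M NaOH, 30% H2O2, 0 °C to rt
Reagents that add atoms: B-allyldiisopinocampheylborane 3 (allyl group), C=CCB([C@@H]1C[C@@H]2C[C@H]([C@H]1C)C2(C)C)[C@@H]1C[C@@H]2C[C@H]([C@H]1C)C2(C)C
Why: Brown asymmetric allylboration through a closed chair (Zimmerman–Traxler) transition state, in which the isopinocampheyl groups of this reagent enantiomer send the allyl group to the si face of an aromatic aldehyde and so set C2 as S, after which alkaline peroxide frees the alcohol from 4.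

Step 3
Reactants: 5 (S)-1-ArA-but-3-en-1-ol
Product: 6 (S)-1-ArA-1-(triethylsilyloxy)but-3-ene
Conditions: TESCl, imidazole, CH2Cl2, 0 °C to rt
Reagents that add atoms: chlorotriethylsilane, CC[Si](Cl)(CC)CC
Why: Standard silylation of a secondary alcohol, with TES chosen because it can later be removed beside a secondary TBS ether.

Step 4
Reactants: 6 (S)-1-ArA-1-(triethylsilyloxy)but-3-ene
Product: 8 (S)-3-ArA-3-(triethylsilyloxy)propanal, via vicinal diol 7 (not isolated)
Conditions: OsO4 (2 mol %), NaIO4 (4 equiv), 2,6-lutidine, dioxane–H2O, rt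
Reagents that add atoms: OsO4 (catalytic oxygen carrier), O=[Os](=O)(=O)=O; NaIO4 (terminal oxygen source), [Na+].[O-]I(=O)(=O)=O
Why: Lemieux–Johnson cleavage (dihydroxylation, then periodate glycol cleavage) touches only the terminal alkene and spares the electron-rich ring A and the benzyl ethers, which ozone might attack, while 2,6-lutidine keeps the medium neutral so that the β-silyloxy aldehyde does not eliminate.

Step 5
Reactants: 8 (S)-3-ArA-3-(triethylsilyloxy)propanal; 3 B-allyldiisopinocampheylborane derived from (+)-α-pinene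
Product: 10 (4S,6S)-6-ArA-6-(triethylsilyloxy)hex-1-en-4-ol, via borinate ester 9 (not isolated)
Conditions: 3 (1.5 equiv), Et2O, −78 °C; then 3 M NaOH, 30% H2O2, 0 °C
Reagents that add atoms: B-allyldiisopinocampheylborane 3 (allyl group), C=CCB([C@@H]1C[C@@H]2C[C@H]([C@H]1C)C2(C)C)[C@@H]1C[C@@H]2C[C@H]([C@H]1C)C2(C)C
Why: Second Brown allylboration, in which the same reagent enantiomer again adds to the si face under reagent control and so sets the pyran C4 carbinol as S, 1,3-syn to C2, with any anti diastereomer removable by chromatography.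

Step 6
Reactants: 10 (4S,6S)-6-ArA-6-(triethylsilyloxy)hex-1-en-4-ol
Product: 11 (4S,6S)-6-ArA-4-(tert-butyldimethylsilyloxy)-6-(triethylsilyloxy)hex-1-ene
Conditions: TBSCl, imidazole, DMAP (cat.), DMF, rt
Reagents that add atoms: tert-butylchlorodimethylsilane, CC(C)(C)[Si](C)(C)Cl
Why: Silylation under non-alkoxide conditions, so that the neighbouring TES group does not migrate and the two oxygens stay differentiated.

Step 7
Reactants: 11 (4S,6S)-6-ArA-4-(tert-butyldimethylsilyloxy)-6-(triethylsilyloxy)hex-1-ene; 12 allyl methyl carbonate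
Product: 13 (E,5S,7S)-7-ArA-5-(tert-butyldimethylsilyloxy)-7-(triethylsilyloxy)hept-2-enyl methyl carbonate
Conditions: 12 (4 equiv), second-generation Hoveyda–Grubbs catalyst (5 mol %), CH2Cl2, 40 °C
Reagents that add atoms: allyl methyl carbonate 12, C=CCOC(=O)OC
Why: Olefin cross-metathesis of two unhindered terminal alkenes, driven by excess partner and loss of ethene, which should favour the more stable E-alkene.

Step 8
Reactants: 13 (E,5S,7S)-7-ArA-5-(tert-butyldimethylsilyloxy)-7-(triethylsilyloxy)hept-2-enyl methyl carbonate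
Product: 14 (E,5S,7S)-7-ArA-5-(tert-butyldimethylsilyloxy)-7-hydroxyhept-2-enyl methyl carbonate
Conditions: HF·pyridine, pyridine, THF, 0 °C
Reagents that add atoms: none
Why: Kinetically selective fluoride desilylation, in which the less shielded TES silicon reacts far faster than TBS and the pyridine-buffered medium is too mild to ionise the benzylic C–O bond or attack the carbonate.

Step 9
Reactants: 14 (E,5S,7S)-7-ArA-5-(tert-butyldimethylsilyloxy)-7-hydroxyhept-2-enyl methyl carbonate
Product: 16 (2S,4S,6R)-2-ArA-4-(tert-butyldimethylsilyloxy)-6-vinyltetrahydropyran, via π-allyl palladium cation 15 (not isolated)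
Conditions: Pd2(dba)3·CHCl3 (2.5 mol %), trans-N,N'-bis[2-(diphenylphosphino)benzoyl]cyclohexane-1,2-diamine (7.5 mol %, a single enantiomer chosen for the 6R closure), degassed CH2Cl2 (0.03 M), 0 °C to rt
Reagents that add atoms: none
Why: Zerovalent palladium bound to the chiral diphosphine ionises the allylic carbonate of 14 to the cationic π-allyl complex 15 of divalent palladium, CO2 is lost, the methoxide so formed takes the proton of the C2 hydroxyl, and the alkoxide attacks the inner allyl carbon C6 on the face away from the metal, which makes O1–C6 and returns the catalyst. The closest known reaction type is the intramolecular Tsuji–Trost asymmetric allylic etherification of hydroxy allylic carbonates to 2-vinyl tetrahydropyrans. The pyran closes in the 6-exo-trig mode; attack at the CH2 end C8 would need an eight-membered ring holding an E-alkene, so ring size secures the branched regiochemistry. C6 is the one new stereocentre: the two diastereomeric forms of 15 exchange the metal between the allyl faces by η3–η1–η3 slippage at the unsubstituted end C8 faster than they cyclise, so the chiral pocket of the ligand chooses the face that closes (Curtin–Hammett control). The substrate pushes the same way, because in the chair-like transition state with ring A equatorial the C4 silyloxy group is axial and a trans closure would set the allyl unit 1,3-diaxial to it, which leaves the 2,6-cis (6R) closure with an equatorial allyl unit. Chemoselectivity rests on the TBS group, which leaves the C2 hydroxyl as the only nucleophile, and on the near-neutral medium, which does not ionise the electron-rich benzylic C2–O bond, so C2 and C4 are carried through unchanged.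

Step 10
Reactants: 17 4-bromo-2-methoxyphenol
Product: 18 1-(benzyloxy)-4-bromo-2-methoxybenzene
Conditions: BnBr, K2CO3, acetone, reflux
Reagents that add atoms: benzyl bromide, BrCc1ccccc1
Why: Williamson ether synthesis on a single phenol, with the aryl bromide inert under these conditions.

Step 11
Reactants: 16 (2S,4S,6R)-2-ArA-4-(tert-butyldimethylsilyloxy)-6-vinyltetrahydropyran; 18 1-(benzyloxy)-4-bromo-2-methoxybenzene
Product: 19 (2S,4S,6R)-2-ArA-6-[(E)-2-ArB-ethenyl]-4-(tert-butyldimethylsilyloxy)tetrahydropyran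
Conditions: Pd(OAc)2 (5 mol %), P(o-tol)3 (12 mol %), Et3N, DMF, 100 °C
Reagents that add atoms: aryl bromide 18 (aryl group), COc1cc(Br)ccc1OCc1ccccc1
Why: Mizoroki–Heck reaction, in which 18 adds oxidatively to zerovalent palladium formed in the flask, the unhindered vinyl group inserts with aryl transfer to the terminal carbon C8, and syn β-hydride loss from C8 gives the conjugated (E)-styrene without involving C6.

Step 12
Reactants: 19 (2S,4S,6R)-2-ArA-6-[(E)-2-ArB-ethenyl]-4-(tert-butyldimethylsilyloxy)tetrahydropyran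
Product: 20 (2S,4S,6R)-2-ArA-6-[(E)-2-ArB-ethenyl]tetrahydropyran-4-ol
Conditions: TBAF, THF, 0 °C to rt
Reagents that add atoms: none
Why: Fluoride desilylation of a secondary TBS ether, placed before the hydrogenolysis so that basic fluoride never meets the oxidation-prone free catechol.

Step 13
Reactants: 20 (2S,4S,6R)-2-ArA-6-[(E)-2-ArB-ethenyl]tetrahydropyran-4-ol
Product: 21 (2S,4S,6S)-2-(3,4-dihydroxy-5-methoxyphenyl)-6-[2-(4-hydroxy-3-methoxyphenyl)ethyl]tetrahydropyran-4-ol (target)
Conditions: H2 (1 atm), 10% Pd/C, EtOAc–EtOH, rt, stopped after uptake of four equivalents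
Reagents that add atoms: none
Why: Heterogeneous catalytic hydrogenation saturates C7=C8 and hydrogenolyses the three aryl benzyl ethers, which cleave much faster than the ring C2–O1 bond, and no stereocentre is touched (the C6 descriptor changes from R to S only through the priority change).

## Compound list

1 | 5-hydroxyvanillin (3,4-dihydroxy-5-methoxybenzaldehyde) | COc1cc(C=O)cc(O)c1O | starting material
2 | 3,4-bis(benzyloxy)-5-methoxybenzaldehyde | COc1cc(C=O)cc(OCc2ccccc2)c1OCc1ccccc1 | intermediate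
3 | B-allyldiisopinocampheylborane, the enantiomer derived from (+)-α-pinene, sold as (−)-Ipc2B(allyl), 1 M in pentane | C=CCB([C@@H]1C[C@@H]2C[C@H]([C@H]1C)C2(C)C)[C@@H]1C[C@@H]2C[C@H]([C@H]1C)C2(C)C | starting material
4 | diisopinocampheylborinate ester of 5 (not isolated) | C=CC[C@H](OB([C@@H]1C[C@@H]2C[C@H]([C@H]1C)C2(C)C)[C@@H]1C[C@@H]2C[C@H]([C@H]1C)C2(C)C)c1cc(OCc2ccccc2)c(OCc2ccccc2)c(OC)c1 | intermediate
5 | (S)-1-[3,4-bis(benzyloxy)-5-methoxyphenyl]but-3-en-1-ol | C=CC[C@H](O)c1cc(OCc2ccccc2)c(OCc2ccccc2)c(OC)c1 | intermediate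
6 | (S)-1-[3,4-bis(benzyloxy)-5-methoxyphenyl]-1-(triethylsilyloxy)but-3-ene | C=CC[C@H](O[Si](CC)(CC)CC)c1cc(OCc2ccccc2)c(OCc2ccccc2)c(OC)c1 | intermediate
7 | (4S)-4-[3,4-bis(benzyloxy)-5-methoxyphenyl]-4-(triethylsilyloxy)butane-1,2-diol, both epimers at the butane C2 (not isolated) | OCC(O)C[C@H](O[Si](CC)(CC)CC)c1cc(OCc2ccccc2)c(OCc2ccccc2)c(OC)c1 | intermediate
8 | (S)-3-[3,4-bis(benzyloxy)-5-methoxyphenyl]-3-(triethylsilyloxy)propanal | O=CC[C@H](O[Si](CC)(CC)CC)c1cc(OCc2ccccc2)c(OCc2ccccc2)c(OC)c1 | intermediate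
9 | diisopinocampheylborinate ester of 10 (not isolated) | C=CC[C@H](OB([C@@H]1C[C@@H]2C[C@H]([C@H]1C)C2(C)C)[C@@H]1C[C@@H]2C[C@H]([C@H]1C)C2(C)C)C[C@H](O[Si](CC)(CC)CC)c1cc(OCc2ccccc2)c(OCc2ccccc2)c(OC)c1 | intermediate
10 | (4S,6S)-6-[3,4-bis(benzyloxy)-5-methoxyphenyl]-6-(triethylsilyloxy)hex-1-en-4-ol (1,3-syn) | C=CC[C@H](O)C[C@H](O[Si](CC)(CC)CC)c1cc(OCc2ccccc2)c(OCc2ccccc2)c(OC)c1 | intermediate
11 | (4S,6S)-6-[3,4-bis(benzyloxy)-5-methoxyphenyl]-4-(tert-butyldimethylsilyloxy)-6-(triethylsilyloxy)hex-1-ene | C=CC[C@H](O[Si](C)(C)C(C)(C)C)C[C@H](O[Si](CC)(CC)CC)c1cc(OCc2ccccc2)c(OCc2ccccc2)c(OC)c1 | intermediate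
12 | allyl methyl carbonate | C=CCOC(=O)OC | starting material
13 | (E,5S,7S)-7-[3,4-bis(benzyloxy)-5-methoxyphenyl]-5-(tert-butyldimethylsilyloxy)-7-(triethylsilyloxy)hept-2-enyl methyl carbonate | COC(=O)OC/C=C/C[C@H](O[Si](C)(C)C(C)(C)C)C[C@H](O[Si](CC)(CC)CC)c1cc(OCc2ccccc2)c(OCc2ccccc2)c(OC)c1 | intermediate
14 | (E,5S,7S)-7-[3,4-bis(benzyloxy)-5-methoxyphenyl]-5-(tert-butyldimethylsilyloxy)-7-hydroxyhept-2-enyl methyl carbonate (key-step precursor) | COC(=O)OC/C=C/C[C@H](O[Si](C)(C)C(C)(C)C)C[C@H](O)c1cc(OCc2ccccc2)c(OCc2ccccc2)c(OC)c1 | intermediate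
15 | cationic π-allyl palladium complex from 14, drawn as its η1 form at C8 with the diphosphine left out (not isolated) | [Pd+]C/C=C/C[C@H](O[Si](C)(C)C(C)(C)C)C[C@H](O)c1cc(OCc2ccccc2)c(OCc2ccccc2)c(OC)c1 | intermediate
16 | (2S,4S,6R)-2-[3,4-bis(benzyloxy)-5-methoxyphenyl]-4-(tert-butyldimethylsilyloxy)-6-vinyltetrahydropyran (2,6-cis, C4 oxygen trans to both) | C=C[C@H]1C[C@H](O[Si](C)(C)C(C)(C)C)C[C@@H](c2cc(OCc3ccccc3)c(OCc3ccccc3)c(OC)c2)O1 | intermediate
17 | 4-bromo-2-methoxyphenol | COc1cc(Br)ccc1O | starting material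
18 | 1-(benzyloxy)-4-bromo-2-methoxybenzene | COc1cc(Br)ccc1OCc1ccccc1 | intermediate
19 | (2S,4S,6R)-2-[3,4-bis(benzyloxy)-5-methoxyphenyl]-6-[(E)-2-(4-benzyloxy-3-methoxyphenyl)ethenyl]-4-(tert-butyldimethylsilyloxy)tetrahydropyran | COc1cc(/C=C/[C@H]2C[C@H](O[Si](C)(C)C(C)(C)C)C[C@@H](c3cc(OCc4ccccc4)c(OCc4ccccc4)c(OC)c3)O2)ccc1OCc1ccccc1 | intermediate
20 | (2S,4S,6R)-2-[3,4-bis(benzyloxy)-5-methoxyphenyl]-6-[(E)-2-(4-benzyloxy-3-methoxyphenyl)ethenyl]tetrahydropyran-4-ol | COc1cc(/C=C/[C@H]2C[C@H](O)C[C@@H](c3cc(OCc4ccccc4)c(OCc4ccccc4)c(OC)c3)O2)ccc1OCc1ccccc1 | intermediate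
21 | (2S,4S,6S)-2-(3,4-dihydroxy-5-methoxyphenyl)-6-[2-(4-hydroxy-3-methoxyphenyl)ethyl]tetrahydropyran-4-ol, CNP0399218.2 | COc1cc(CC[C@H]2C[C@H](O)C[C@@H](c3cc(O)c(O)c(OC)c3)O2)ccc1O | target

## Step count and risks

Total step count: 13. Longest linear sequence: 12 (steps 1–9 and 11–13, from 1).

**Step 9.**
- What may go wrong: slow or unselective ring closure. Incomplete exchange of the allyl faces, carry-over of Z-alkene from step 7, or β-hydride loss to a diene would erode the 2,6-cis selectivity or the conversion.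
- Fallback: oxa-Michael closure in place of allylic substitution, setting out from 11 and coming back at 19.
- Cross-metathesis of 11 with crotonaldehyde (second-generation Hoveyda–Grubbs catalyst, CH2Cl2, 40 °C) gives the bis-silylated (E)-enal F1.
- Buffered HF·pyridine frees the C2 hydroxyl to give the hydroxy enal F2.
- Under pyrrolidine/benzoic acid catalysis this closes reversibly to the thermodynamically preferred 2,6-cis pyranyl acetaldehyde F3.
- The aryl Grignard reagent F4, made from 18 and Mg turnings in THF, adds to F3 at −78 °C to give the benzylic alcohol F5 (both C8 epimers).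
- MsCl/Et3N converts it into the labile mesylate F6, which eliminates on addition of DBU in the same flask to give 19.

**Step 11.**
- What may go wrong: sluggish oxidative addition of the electron-rich bromide, β-hydride loss toward C6–H with migration of the double bond into the enol ether position (this would erase C6), or opening of the allylic C6–O1 bond at 100 °C.
- Fallback: hydroboration and sp3–sp2 coupling in place of the Heck reaction, setting out from 16 and coming back at 21.
- 9-BBN-H adds to the vinyl group of 16 (THF, rt) to give the B-alkyl borane F7.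
- B-alkyl Suzuki–Miyaura coupling with 18 (PdCl2(dppf), Cs2CO3, DMF–H2O, 50 °C) gives the saturated tribenzyl silyl ether F8.
- TBAF in THF gives the saturated tribenzyl alcohol F9, and hydrogenolysis (H2, 10% Pd/C) gives 21.
- This path never holds an allylic ether during hydrogenation.

**Step 8.**
- What may go wrong: incomplete discrimination between the two silyl ethers, or solvolysis at the electron-rich benzylic carbon with loss of the C2 configuration.
- Fallback: cyclisation without hydroxyl differentiation, setting out from 13 and coming back at 20.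
- Excess HF·pyridine in THF at rt strips both silyl groups from 13 to give the syn-diol carbonate F10.
- The catalyst system of step 9 closes it to the 4-hydroxy-6-vinyl pyran F11. Ring size is now the selector, because the C4 hydroxyl could only reach the inner allyl carbon by forming an oxetane.
- Heck coupling with 18 under the conditions of step 11 gives 20 directly and makes step 12 unnecessary.

## Further compounds

F1 | step 9 | (E,5S,7S)-7-[3,4-bis(benzyloxy)-5-methoxyphenyl]-5-(tert-butyldimethylsilyloxy)-7-(triethylsilyloxy)hept-2-enal | O=C/C=C/C[C@H](O[Si](C)(C)C(C)(C)C)C[C@H](O[Si](CC)(CC)CC)c1cc(OCc2ccccc2)c(OCc2ccccc2)c(OC)c1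
F2 | step 9 | (E,5S,7S)-7-[3,4-bis(benzyloxy)-5-methoxyphenyl]-5-(tert-butyldimethylsilyloxy)-7-hydroxyhept-2-enal | O=C/C=C/C[C@H](O[Si](C)(C)C(C)(C)C)C[C@H](O)c1cc(OCc2ccccc2)c(OCc2ccccc2)c(OC)c1
F3 | step 9 | 2-{2,6-cis-6-[3,4-bis(benzyloxy)-5-methoxyphenyl]-4-(tert-butyldimethylsilyloxy)tetrahydropyran-2-yl}acetaldehyde | O=CC[C@H]1C[C@H](O[Si](C)(C)C(C)(C)C)C[C@@H](c2cc(OCc3ccccc3)c(OCc3ccccc3)c(OC)c2)O1
F4 | step 9 | (4-benzyloxy-3-methoxyphenyl)magnesium bromide | COc1cc([Mg]Br)ccc1OCc1ccccc1
F5 | step 9 | 1-(4-benzyloxy-3-methoxyphenyl)-2-{2,6-cis-6-[3,4-bis(benzyloxy)-5-methoxyphenyl]-4-(tert-butyldimethylsilyloxy)tetrahydropyran-2-yl}ethanol, both carbinol epimers | COc1cc(C(O)C[C@H]2C[C@H](O[Si](C)(C)C(C)(C)C)C[C@@H](c3cc(OCc4ccccc4)c(OCc4ccccc4)c(OC)c3)O2)ccc1OCc1ccccc1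
F6 | step 9 | methanesulfonate of F5 | COc1cc(C(OS(C)(=O)=O)C[C@H]2C[C@H](O[Si](C)(C)C(C)(C)C)C[C@@H](c3cc(OCc4ccccc4)c(OCc4ccccc4)c(OC)c3)O2)ccc1OCc1ccccc1
F7 | step 11 | 9-{2-[2,6-cis-6-(3,4-bis(benzyloxy)-5-methoxyphenyl)-4-(tert-butyldimethylsilyloxy)tetrahydropyran-2-yl]ethyl}-9-borabicyclo[3.3.1]nonane | C(C[C@H]1C[C@H](O[Si](C)(C)C(C)(C)C)C[C@@H](c2cc(OCc3ccccc3)c(OCc3ccccc3)c(OC)c2)O1)B1C2CCCC1CCC2
F8 | step 11 | (2S,4S,6S)-2-[3,4-bis(benzyloxy)-5-methoxyphenyl]-6-[2-(4-benzyloxy-3-methoxyphenyl)ethyl]-4-(tert-butyldimethylsilyloxy)tetrahydropyran | COc1cc(CC[C@H]2C[C@H](O[Si](C)(C)C(C)(C)C)C[C@@H](c3cc(OCc4ccccc4)c(OCc4ccccc4)c(OC)c3)O2)ccc1OCc1ccccc1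
F9 | step 11 | (2S,4S,6S)-2-[3,4-bis(benzyloxy)-5-methoxyphenyl]-6-[2-(4-benzyloxy-3-methoxyphenyl)ethyl]tetrahydropyran-4-ol | COc1cc(CC[C@H]2C[C@H](O)C[C@@H](c3cc(OCc4ccccc4)c(OCc4ccccc4)c(OC)c3)O2)ccc1OCc1ccccc1
F10 | step 8 | (E,5S,7S)-7-[3,4-bis(benzyloxy)-5-methoxyphenyl]-5,7-dihydroxyhept-2-enyl methyl carbonate | COC(=O)OC/C=C/C[C@H](O)C[C@H](O)c1cc(OCc2ccccc2)c(OCc2ccccc2)c(OC)c1
F11 | step 8 | (2S,4S,6R)-2-[3,4-bis(benzyloxy)-5-methoxyphenyl]-6-vinyltetrahydropyran-4-ol | C=C[C@H]1C[C@H](O)C[C@@H](c2cc(OCc3ccccc3)c(OCc3ccccc3)c(OC)c2)O1
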